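A small charge of substrate meets 0.95 equiv of coupling partner and 1 equiv of rival reagent in a closed flask, and I want to know how much target stands at the end, in this set-up and in three others.

| setting | Wednesday's | Thursday's | Saturday's | birch | larch | oak | ash |
|---|---|---|---|---|---|---|---|
| substrate | 0.50 M | 0.50 M | 0.50 M | 0.50 M | 0.50 M | 0.50 M | 0.50 M |
| coupling partner | 0.95 equiv | 0.95 equiv | 0.95 equiv | 0.950 equiv (fed, over 4.80 d) | 0.950 equiv | 0.950 equiv | 0.950 equiv |
| rival reagent | 1 equiv | 0.50 equiv | 2 equiv | 1.00 equiv | 1.00 equiv (fed, over 4.80 d) | 1.00 equiv | 1.00 equiv |
| remark | run made earlier | run made earlier | run made earlier | all but coupling partner at the start; coupling partner goes in evenly over 4.80 d, the run ends at 6.0 d | all but rival reagent at the start; rival reagent goes in evenly over 4.80 d, the run ends at 6.0 d | a closed flask charged with all of it at once and left for 6.0 d | one stirred flow tank at steady state, fed with the mixture as stated, mean residence time 6.0 d |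
| time |  |  |  | 6.0 d | 6.0 d | 6.0 d |  |

| run | time / d | target / % |
|---|---|---|
| Wednesday's | 0.500 | 73.7 |
| Wednesday's | 1.04 | 68.9 |
| Wednesday's | 1.67 | 65.0 |
| Wednesday's | 2.08 | 62.7 |
| Wednesday's | 2.50 | 61.2 |
| Wednesday's | 3.00 | 60.1 |
| Wednesday's | 4.00 | 58.3 |
| Thursday's | 0.417 | 80.6 |
| Thursday's | 1.04 | 78.1 |
| Thursday's | 2.08 | 73.8 |
| Thursday's | 3.00 | 72.0 |
| Thursday's | 4.00 | 71.1 |
| Thursday's | 6.00 | 69.7 |
| Thursday's | 8.00 | 68.9 |
| Saturday's | 1.04 | 57.0 |
| Saturday's | 2.08 | 50.4 |
| Saturday's | 3.00 | 46.7 |
| Saturday's | 4.00 | 44.7 |
| Saturday's | 5.00 | 42.4 |
| Saturday's | 6.00 | 42.3 |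
| Saturday's | 8.00 | 41.4 |

(standard deviation of a reading: 0.3 percentage points)

- the stated concentrations are those of everything mixed, before any reaction; amounts are the same in each set-up
- the feed brings no volume worth counting
- the earlier runs were made in a closed, stirred flask

- the set-up with the highest amount of target at the outlet or at the end, in percent of the substrate put in ("none" if the first two lie within 2 percentage points) (birch / larch / oak / ash / none)
- amount of target at the outlet or at the end, in percent of the substrate put in, birch
- amount of target at the outlet or at the end, in percent of the substrate put in, larch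
- amount of target at the outlet or at the end, in percent of the substrate put in, oak
- amount of target at the outlet or at the end, in percent of the substrate put in, ash

I watch Wednesday's run in slow motion; it has oak's recipe. In the first instants target forms quickly: by 0.500 d it already reads 73.7%. In the middle it sinks, to 62.7% at 2.08 d, and the sinking slows: the first two readings differ by 4.8 percentage points, the last two by 1.8 points, although the last two lie further apart in time. Near the end the run is drifting towards a plateau.

To reckon that end state, I assume that each target takes one coupling partner, so the partner charge is a ceiling on target. Wednesday's last reading over its ceiling is 61.4%, and this surviving share of the ceiling I call the keep, K. Thursday's run, with 0.50 equiv of rival reagent, reads 72.5%, and Saturday's, with 2 equiv, reads 43.6%. So K, read at 8.00 d in those two runs and at 4.00 d in Wednesday's, is lower with more rival reagent, and I take rival reagent to be what consumes target. Oak should stand at K times its ceiling, 58.3%, and a little lower for the drift after 4.00 d. I carry K to flasks charged at once; for the fed flasks and the tank, where the reagents meet in another order, I commit to no figure.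

The forecast, made from the same runs, names larch as best, with birch at 2%, larch at 86%, oak at 57% and ash at 47%; for larch it argues that “coupling finishes before much rival arrives”. On oak it stands close to my figure.

The flasks give 47.6% in birch, 48.1% in larch, 56.0% in oak and 50.1% in ash, so oak is best, with a keep of 58.9%. substrate + coupling partner → target (k = 2.17 L mol⁻¹ h⁻¹); substrate + rival reagent → side product (k = 0.101 L mol⁻¹ h⁻¹); rival reagent + target → over-reaction product (k = 0.0534 L mol⁻¹ h⁻¹); 2 rival reagent → self-condensation product (k = 0.0758 L mol⁻¹ h⁻¹)

In oak the substrate's half-life by coupling at 0.0352 d is 0.054 d, shorter than the target's half-life by over-reaction at that same moment, 1.2 d, which is itself short against the 6.0 d of the run; oak ends with 34.7% of the substrate charged as over-reaction product. In one more flask like oak but with 0.240 equiv of coupling partner, the limiting reagent there with 0% of its charge left, K gives 14.7%, and that flask ends at 15.7%.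

(The data come from a simulation for substances that don't exist; scatter was added.)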